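## Retrosynthetic overview
1. Target ⇒ 2-iodo-5-methylphenol + a (Z)-β-boryl enol ether, joined by Suzuki–Miyaura coupling with retention. The Z geometry (O cis to CH2OH) comes from syn H–B addition to a γ-hydroxy ynol ether.
2. Ynol ether ⇒ (S)-encecalol + trichloroethylene (the two enol carbons) + formaldehyde (the CH2OH carbon). The C–O bond at the stereocentre is never broken.
3. (S)-Encecalol ⇒ encecalin (asymmetric transfer hydrogenation sets S) ⇒ 6-acetyl-7-hydroxy-2,2-dimethylchromene (O-methylation).
4. Key step: both chromene rings come from acyclic partners, a tris(silyloxy)triene and but-3-yn-2-one. [4+2]/aromatisation forms the benzene ring first, then o-quinone methide/oxa-6π closes the pyran ring in the same flask.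
5. Triene ⇒ methyl acetoacetate + prenal (γ-aldol, then silylation). The cresol ring is bought.

Assumption: the SMILES is read as (S) at the benzylic carbon and (Z) at the enol ether, meaning the alkoxy O is cis to CH2OH and the vinyl H is cis to the aryl ring.

## Route

Step 1
Reactants: 1 methyl acetoacetate; 2 prenal (3-methylbut-2-enal)
Product: 3 methyl 5-hydroxy-7-methyl-3-oxooct-6-enoate (racemic)
Conditions: LDA (2.1 equiv), THF, 0 °C; then 2, −78 °C; sat. aq NH4Cl
Reagents that add atoms: none
Why: This is a Weiler-type γ-selective aldol, in which the doubly deprotonated β-keto ester reacts only at its terminal carbon and adds 1,2 to the enal; the new carbinol centre is racemic and is erased in step 3.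

Step 2
Reactants: 3 methyl 5-hydroxy-7-methyl-3-oxooct-6-enoate
Product: 4 (3Z)-1-methoxy-7-methyl-1,3,5-tris(trimethylsilyloxy)octa-1,3,6-triene (racemic, used crude)
Conditions: TMSOTf (3.3 equiv), Et3N (4.5 equiv), Et2O, 0 °C → rt; decant from the ammonium salt layer, concentrate
Reagents that add atoms: trimethylsilyl trifluoromethanesulfonate, C[Si](C)(C)OS(=O)(=O)C(F)(F)F
Why: Soft enolisation with silyl triflate/amine (bis-silylation of a 1,3-dicarbonyl to a Chan-type diene) caps the alcohol and builds the 1,1,3-trioxygenated diene without a strong base that could cause E1cB loss of the δ-oxygen; the thermodynamic 3Z enol ether puts the side chain on the outside of the s-cis diene, and no stereocentre is set.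

Step 3 (key step)
Reactants: 4 (3Z)-1-methoxy-7-methyl-1,3,5-tris(trimethylsilyloxy)octa-1,3,6-triene; 5 but-3-yn-2-one
Product: 9 1-(7-hydroxy-2,2-dimethyl-2H-chromen-6-yl)ethanone (eupatoriochromene), via cyclohexadiene cycloadduct 6 (not isolated), via tris-silylated acetophenone 7 (not isolated), via o-quinone methide 8 (not isolated)
Conditions: 5 (1.3 equiv), BHT (1 mol %), toluene (0.2 M), 0 → 70 °C; then THF, 1 M aq HCl, 23 → 45 °C, same flask
Reagents that add atoms: none
Why: Proposed new method: the nucleophilic C4 of diene 4 bonds to the alkyne CH and the ketene-acetal carbon bonds to the acyl-bearing carbon (Brassard/Chan-diene Diels–Alder benzannulation with an ynone), loss of MeOH aromatises 6 to 7 (benzene ring), and acid desilylation ionises the allylic/benzylic C–O bond to o-quinone methide 8, whose oxa-6π electrocyclisation closes the pyran; only the hydroxyl para to the acetyl group is ortho to the side chain, so only the linear chromene can form; the closest known reaction type is the carbene benzannulation/o-quinone-methide/electrocyclisation cascade to chromenes; no stereocentre survives.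

Step 4
Reactants: 9 1-(7-hydroxy-2,2-dimethyl-2H-chromen-6-yl)ethanone
Product: 10 1-(7-methoxy-2,2-dimethyl-2H-chromen-6-yl)ethanone (encecalin)
Conditions: MeI (2 equiv), K2CO3, acetone, reflux
Reagents that add atoms: iodomethane, CI
Why: Williamson O-methylation of the only free, chelated phenol works at reflux; the ketone and the chromene alkene are inert and no stereocentre is involved.

Step 5
Reactants: 10 encecalin
Product: 11 (1S)-1-(7-methoxy-2,2-dimethyl-2H-chromen-6-yl)ethanol ((S)-encecalol)
Conditions: RuCl[(S,S)-TsDPEN](p-cymene) (0.5 mol %), HCO2Na (5 equiv), H2O–MeOH 1:1, 40 °C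
Reagents that add atoms: none
Why: In this Noyori–Ikariya asymmetric transfer hydrogenation the (S,S)-catalyst delivers hydride to the Re face of the aryl methyl ketone and gives the S alcohol; the slightly basic formate medium prevents SN1 racemisation of this very electron-rich benzylic alcohol and leaves the chromene alkene untouched.

Step 6
Reactants: 11 (S)-encecalol; 12 trichloroethylene; 13 paraformaldehyde
Product: 16 3-{(1S)-1-(7-methoxy-2,2-dimethyl-2H-chromen-6-yl)ethoxy}prop-2-yn-1-ol, via (E)-1,2-dichlorovinyl ether 14 (not isolated), via lithium alkoxyacetylide 15 (not isolated)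
Conditions: KH (1.2 equiv), THF, 0 °C; 12 (1.1 equiv), −50 °C → rt; n-BuLi (2.3 equiv), −78 → −40 °C; 13 (4 equiv), −40 → 10 °C; H2O quench; used crude, kept below 20 °C
Reagents that add atoms: n-butyllithium, [Li]CCCC (its Li stays only in intermediate 15)
Why: In the Greene ynol-ether synthesis the potassium alkoxide undergoes addition–elimination on trichloroethylene to give 14, n-BuLi effects dehydrochlorination and Cl/Li exchange to give 15, and the acetylide adds to formaldehyde; everything is basic and the C–O bond at the stereocentre is never broken, so S is retained.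

Step 7
Reactants: 16 3-{(1S)-1-(7-methoxy-2,2-dimethyl-2H-chromen-6-yl)ethoxy}prop-2-yn-1-ol; 17 2-iodo-5-methylphenol
Product: 19 2-[(1Z)-3-hydroxy-1-{(1S)-1-(7-methoxy-2,2-dimethyl-2H-chromen-6-yl)ethoxy}prop-1-en-2-yl]-5-methylphenol (target), via bis(pinacolboryl) enol ether 18 (not isolated)
Conditions: HBpin (1.05 equiv), THF, 0 °C; then CuCl/Xantphos/NaOt-Bu (5/5/10 mol %), HBpin (1.2 equiv), rt; then 17 (1.1 equiv), Pd(OAc)2/SPhos (3/6 mol %), 3 M aq K3PO4, 40 °C; pH 7 buffer; Et3N-deactivated silica
Reagents that add atoms: pinacolborane, [H]B1OC(C)(C)C(C)(C)O1 (its Bpin groups stay only in intermediate 18)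
Why: Cu–H-catalysed syn-hydroboration puts hydride on the electrophilic O-bearing alkyne carbon and Cu, then Bpin, on the carbon next to CH2O (ynol-ether polarisation and the propargylic inductive effect reinforce each other), so H and B are cis and OR is cis to CH2O (Z); the stereoretentive Suzuki–Miyaura coupling then replaces B by the aryl group while aqueous base frees the O–Bpin, and the basic medium preserves the enol ether, the hindered chromene alkene and the S centre.

## Compound list
1 | methyl acetoacetate | COC(=O)CC(C)=O | starting material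
2 | prenal (3-methylbut-2-enal) | CC(C)=CC=O | starting material
3 | methyl 5-hydroxy-7-methyl-3-oxooct-6-enoate (racemic) | COC(=O)CC(=O)CC(O)C=C(C)C | intermediate
4 | (3Z)-1-methoxy-7-methyl-1,3,5-tris(trimethylsilyloxy)octa-1,3,6-triene (racemic, C1=C2 geometry irrelevant) | COC(O[Si](C)(C)C)=C/C(O[Si](C)(C)C)=C/C(O[Si](C)(C)C)C=C(C)C | intermediate
5 | but-3-yn-2-one | CC(=O)C#C | starting material
6 | cyclohexa-1,4-diene Diels–Alder adduct (diastereomer mixture, not isolated) | COC1(O[Si](C)(C)C)C=C(O[Si](C)(C)C)C(C(O[Si](C)(C)C)C=C(C)C)C=C1C(C)=O | intermediate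
7 | 1-{2,4-bis(trimethylsilyloxy)-5-[3-methyl-1-(trimethylsilyloxy)but-2-enyl]phenyl}ethanone (racemic, not isolated) | CC(=O)c1cc(C(O[Si](C)(C)C)C=C(C)C)c(O[Si](C)(C)C)cc1O[Si](C)(C)C | intermediate
8 | 4-acetyl-3-hydroxy-6-(3-methylbut-2-enylidene)cyclohexa-2,4-dienone, the o-quinone methide (not isolated) | CC(=O)C1=CC(=CC=C(C)C)C(=O)C=C1O | intermediate
9 | 1-(7-hydroxy-2,2-dimethyl-2H-chromen-6-yl)ethanone (eupatoriochromene) | CC(=O)c1cc2c(cc1O)OC(C)(C)C=C2 | intermediate
10 | 1-(7-methoxy-2,2-dimethyl-2H-chromen-6-yl)ethanone (encecalin) | COc1cc2c(cc1C(C)=O)C=CC(C)(C)O2 | intermediate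
11 | (1S)-1-(7-methoxy-2,2-dimethyl-2H-chromen-6-yl)ethanol ((S)-encecalol) | COc1cc2c(cc1[C@H](C)O)C=CC(C)(C)O2 | intermediate
12 | trichloroethylene | ClC=C(Cl)Cl | starting material
13 | paraformaldehyde (reacts as formaldehyde) | C=O | starting material
14 | 6-{(1S)-1-[(E)-1,2-dichlorovinyloxy]ethyl}-7-methoxy-2,2-dimethyl-2H-chromene (not isolated) | COc1cc2c(cc1[C@H](C)O/C(Cl)=C\Cl)C=CC(C)(C)O2 | intermediate
15 | lithium 2-{(1S)-1-(7-methoxy-2,2-dimethyl-2H-chromen-6-yl)ethoxy}acetylide (not isolated) | COc1cc2c(cc1[C@H](C)OC#C[Li])C=CC(C)(C)O2 | intermediate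
16 | 3-{(1S)-1-(7-methoxy-2,2-dimethyl-2H-chromen-6-yl)ethoxy}prop-2-yn-1-ol | COc1cc2c(cc1[C@H](C)OC#CCO)C=CC(C)(C)O2 | intermediate
17 | 2-iodo-5-methylphenol | Cc1ccc(I)c(O)c1 | starting material
18 | (Z)-enol ether carrying vinyl-Bpin (trans to the alkoxy O) and CH2O-Bpin (cis to the alkoxy O), S at the benzylic carbon (not isolated) | COc1cc2c(cc1[C@H](C)O/C=C(\COB1OC(C)(C)C(C)(C)O1)B1OC(C)(C)C(C)(C)O1)C=CC(C)(C)O2 | intermediate
19 | 2-[(1Z)-3-hydroxy-1-{(1S)-1-(7-methoxy-2,2-dimethyl-2H-chromen-6-yl)ethoxy}prop-1-en-2-yl]-5-methylphenol (CNP0279099.1) | COc1cc2c(cc1[C@H](C)O/C=C(\CO)c1ccc(C)cc1O)C=CC(C)(C)O2 | target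

## Step count and risks
Total steps: 7. Longest linear sequence: 7 (1 → 3 → 4 → 9 → 10 → 11 → 16 → 19).

**Most likely to fail: step 3.**
- The 4-branched diene may react slowly while the ynone polymerises.
- The allylic silyloxy group may be lost before the arene exists.
- Fallback, setting out from prenal 2 and buying the arene:
  - Condense 2 with commercial 3-methoxyphenol (PhB(OH)2, AcOH, toluene, reflux, water removal; o-quinone-methide/oxa-6π chromenylation). This gives 7-methoxy-2,2-dimethyl-2H-chromene (precocene I) F1.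
  - Acetylate the position para to the ring oxygen and ortho to OMe by Friedel–Crafts acylation (Ac2O, cat. Sc(OTf)3, MeNO2).
  - This comes back to the route at encecalin 10 and skips steps 1–4.

**Second: step 7.**
- Ynol ether 16 can rearrange ([3,3] or retro-ene) on warming.
- The vinyl-copper species can lose the neighbouring oxygen to give an alkoxyallene.
- The boron may end up on the wrong carbon.
- Fallback, setting out from (S)-encecalol 11 and forming the enol C–O bond instead of the C–aryl bond:
  - Silylate commercial 2-bromo-5-methylphenol (TBSCl, imidazole) to tert-butyl(2-bromo-5-methylphenoxy)dimethylsilane F2.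
  - Treat with Mg in THF to give [2-(tert-butyldimethylsilyloxy)-4-methylphenyl]magnesium bromide F3.
  - Add F3 to propargyl alcohol (pre-deprotonated with EtMgBr; CuI 15 mol %). This is an anti-carbomagnesiation through the five-membered magnesium alkoxide chelate.
  - Quench with I2 to obtain (Z)-2-[2-(tert-butyldimethylsilyloxy)-4-methylphenyl]-3-iodoprop-2-en-1-ol F4, with I cis to CH2OH.
  - Protect with TBSCl to give (Z)-vinyl iodide bis-TBS ether F5.
  - Couple F5 with 11 with retention (CuI, 3,4,7,8-tetramethyl-1,10-phenanthroline, Cs2CO3, toluene, 80 °C) to give the bis-TBS ether of the target F6.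
  - Remove both silyl groups with TBAF (THF, 0 °C).
  - This comes back at target 19 and also bypasses step 6.

**Third: step 2.**
- The prenyl-type allylic silyl ether may ionise.
- The aldol may revert or eliminate during triple silylation.
- Fallback, setting out from methyl acetoacetate 1:
  - Alkylate its dianion with prenyl bromide to methyl 7-methyl-3-oxooct-6-enoate F7, which has no β-leaving group.
  - Silylate to (3Z)-1-methoxy-7-methyl-1,3-bis(trimethylsilyloxy)octa-1,3,6-triene F8.
  - Cycloadd F8 to 5 and hydrolyse to 1-[2,4-dihydroxy-5-(3-methylbut-2-enyl)phenyl]ethanone F9.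
  - Close the pyran oxidatively with DDQ (toluene, reflux; hydride abstraction, o-quinone methide, oxa-6π).
  - This comes back at 9.

## Further compounds
F1 | step 3 | 7-methoxy-2,2-dimethyl-2H-chromene (precocene I) | COc1ccc2c(c1)OC(C)(C)C=C2
F2 | step 7 | tert-butyl(2-bromo-5-methylphenoxy)dimethylsilane | Cc1ccc(Br)c(O[Si](C)(C)C(C)(C)C)c1
F3 | step 7 | [2-(tert-butyldimethylsilyloxy)-4-methylphenyl]magnesium bromide | Cc1ccc([Mg]Br)c(O[Si](C)(C)C(C)(C)C)c1
F4 | step 7 | (Z)-2-[2-(tert-butyldimethylsilyloxy)-4-methylphenyl]-3-iodoprop-2-en-1-ol | I/C=C(\CO)c1ccc(C)cc1O[Si](C)(C)C(C)(C)C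
F5 | step 7 | (Z)-vinyl iodide bis-TBS ether | I/C=C(\CO[Si](C)(C)C(C)(C)C)c1ccc(C)cc1O[Si](C)(C)C(C)(C)C
F6 | step 7 | bis-TBS ether of the target | COc1cc2c(cc1[C@H](C)O/C=C(\CO[Si](C)(C)C(C)(C)C)c1ccc(C)cc1O[Si](C)(C)C(C)(C)C)C=CC(C)(C)O2
F7 | step 2 | methyl 7-methyl-3-oxooct-6-enoate | COC(=O)CC(=O)CCC=C(C)C
F8 | step 2 | (3Z)-1-methoxy-7-methyl-1,3-bis(trimethylsilyloxy)octa-1,3,6-triene | COC(O[Si](C)(C)C)=C/C(O[Si](C)(C)C)=C/CC=C(C)C
F9 | step 2 | 1-[2,4-dihydroxy-5-(3-methylbut-2-enyl)phenyl]ethanone | CC(=O)c1cc(CC=C(C)C)c(O)cc1O
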